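(The constants used here are assumed.)

In this flask the protic impurity at first takes the solid substrate at 0.0720 h⁻¹ of the charge, faster than that solid goes into solution at 0.0170 h⁻¹, so the question is whether the impurity can use up its whole charge while solid remains.

    solid substrate ⇌ dissolved substrate, rate k1*(cs1 - [dissolved substrate]) while solid is left; crystals form when [dissolved substrate] > cs1 (cs1 = 0.67 M, k1 = 0.0254 h⁻¹)
    dissolved substrate + partner ⇌ target (K2 = 14 M⁻¹, k2 = 2.98 M⁻¹ h⁻¹)
    solid reagent ⇌ partner, rate k3*(cs3 - [partner]) while solid is left; crystals form when [partner] > cs3 (cs3 = 0.93 M, k3 = 0.0832 h⁻¹)
    solid substrate + protic impurity → quenched substrate (k4 = 0.360 M⁻¹ h⁻¹)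

solid substrate 1.0 M; solid reagent 1.10 equiv; protic impurity 0.200 M; time 10 d

- the target standing at 10 d, as a percentage of the solid substrate charged
- concentration of dissolved substrate in solution at 10 d, in percent of saturation

Suppose it can: then 80.0% of the charge survives, and you need 47.0 h to dissolve it at full speed. With the solid at a mean level of 40.0% of the charge over that stretch, the impurity's lifetime is 6.94 h. Their ratio is 6.77, and this count of impurity lifetimes within the life of the solid leaves, by this estimate, 0.115% of the impurity's charge, so the supposition stands to within that remainder. The solid reagent needs 14.2 h at full speed, and both times are shorter than the run, so I let the surviving substrate and the partner reach the equilibrium of the coupling, which gives target 68.3% of the charge and saturation 17.5%. Those full-speed times are shortest times, since dissolving slows as the solution fills, and that equilibrium puts the partner at 0.417 M, under its solubility of 0.93 M, as it must be for the solid reagent to dissolve whole.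

The forecast says 68.3% (67% to 69.5%) and 17.5% (16.5% to 18.7%), holding that “the final state is true equilibrium”.

The flask gives 68.3% and 17.5%, with 0.058% of the impurity's charge left. In the neighbour charged with 0.50 M of impurity the count falls to 2.64, which leaves 7.14% of that charge by reckoning; that neighbour holds 2.71% of its impurity charge, with target at 46.2%. The first flask stands at 0% solid substrate and 0% solid reagent at 10.0 d, and the coupling's relaxation half-life of 0.384 h is short against the run. At 100 d that flask still holds target at 68.3% and impurity at 0.0576%.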